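The easy step came first: Saturday's flask showed 0.2 % of its solid substrate at 0.833 d, so a small charge went into solution early. Tuesday's flask, with its large charge, still showed 77.6 % as solid at 6.00 d, and its target had reached 7.8 %.

| flask | solid substrate | reagent | remark | time |
|---|---|---|---|---|
| Saturday's | 23 mM | 42 mM | run made earlier |  |
| Tuesday's | 170 mM | 42 mM | run made earlier |  |
| Thursday's | 40 mM | 85 mM | run made earlier |  |
| noon | 120 mM | 42.0 mM |  | 8.0 d |
| dusk | 25 mM | 150 mM |  | 8.0 d |
| autumn | 25 mM | 80.0 mM |  | 8.0 d |
| midnight | 40 mM | 42.0 mM |  | 8.0 d |
| summer | 20 mM | 120 mM |  | 8.0 d |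

| run | time / d | target / % | solid substrate / % |
|---|---|---|---|
| Saturday's | 0.833 | 6.8 | 0.2 |
| Saturday's | 1.67 | 18.1 | 0.1 |
| Saturday's | 2.50 | 28.2 | 0 |
| Saturday's | 3.00 | 32.4 | 0.1 |
| Saturday's | 4.00 | 38.1 | 0 |
| Saturday's | 5.00 | 41.7 | 0 |
| Saturday's | 6.00 | 43.6 | 0.1 |
| Tuesday's | 0.333 | 0.5 | 88.0 |
| Tuesday's | 0.833 | 1.5 | 86.2 |
| Tuesday's | 1.67 | 2.9 | 83.4 |
| Tuesday's | 2.50 | 4.8 | 81.2 |
| Tuesday's | 3.00 | 4.9 | 80.4 |
| Tuesday's | 4.00 | 6.1 | 79.3 |
| Tuesday's | 6.00 | 7.8 | 77.6 |
| Thursday's | 0.500 | 3.2 | 38.5 |
| Thursday's | 1.25 | 14.4 | 14.9 |
| Thursday's | 2.50 | 32.0 | 0.5 |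
| Thursday's | 4.00 | 40.5 | 0 |
| Thursday's | 6.00 | 43.1 | 0 |

(standard deviation of a reading: 0.3 percentage points)

* ranking by amount of target, in percent of the solid substrate charged, from high to low, at 8.0 d (noon / dusk / autumn / midnight / summer)
* the same order at 40 h (noon / dusk / autumn / midnight / summer)
* the amount of target, in percent of the solid substrate charged of the flask you put first, at 8.0 d
* the amount of target, in percent of the solid substrate charged of the flask you put last, at 8.0 d

- given per volume of solution although it is solid: solid substrate
- at the start none of the solid substrate is in solution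
- what has only dissolved of solid substrate counts as not reacted

But Saturday's and Thursday's flasks, whose solid read 0.1 % and 0 % at their last points, read 43.6 % and 43.1 % of target there, although each held more reagent than solid substrate. So I read the slowing as a balance that could run both ways, supposing that each target spends one reagent and brings one by-product.

I kept one number, 0.193, from Thursday's last reading: the balance number, a reaction quotient, is the target fraction squared, divided by the fraction of the charge not turned into target and by the reagent equivalents not spent on target. Saturday's last reading gave 0.242, but I used Thursday's, which had more reagent per charge.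

Summer and dusk both carry 6.00 equivalents, so my reckoning gave them one value, 62.4 %, and could not separate them.

The forecast differed. It gave autumn > summer > dusk > midnight > noon at 8.0 d and dusk > summer > autumn > midnight > noon at 40 h, with 44.5 % for its first flask and 13 % for its last, holding that “That plateau barely changes with reagent”.

Summer came first at 59.0 %, in the order summer > dusk > autumn > midnight > noon, and noon came last at 11.1 %; at 40 h the order was dusk > summer > autumn > midnight > noon.

    2 starting material → homo dimer (k = 5.70 × 10⁻⁵ /M/min)
    solid substrate ⇌ starting material, rate k2*(cs2 - [starting material]) while solid is left; crystals form when [starting material] > cs2 (solubility = 18.0 mM, k = 0.0110 /min)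
    intermediate ⇌ target + by-product (K = 0.0250 M, k = 5.00 × 10⁻⁴ /min)
    starting material + reagent ⇌ intermediate (K = 21.0 /M, k = 0.0100 /M/min)

Summer held 27.9 % as intermediate and 13.0 % as starting material at 8.00 d, and both count in the balance number as charge not turned into target. Summer's own result puts that number at 0.157, which is lower than Thursday's. With Thursday's value and autumn's 3.20 equivalents, I reckoned 50.7 %, and autumn gave 51.6 %.

The data are simulated with constants of no real substance; scatter was added.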